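- Early times tell you how fast a flask starts and late times how far it got, so read the charges and readings below for both the first rate and the slowing that ends in the final E.

| flask | X | J | L | time |
|---|---|---|---|---|
| south | 0.250 M | 0.275 M | 0.00130 M |  |
| east | 0.130 M | 0.155 M | 0.00130 M |  |
| south-east | 0.250 M | 0.410 M | 0.00130 M |  |
| north | 0.250 M | 0.275 M | 0.00390 M |  |
| north-west | 0.100 M | 0.275 M | 0.00130 M | 110 min |

| run | time / min | [E] / M |
|---|---|---|
| south run | 6.3 | 0.0118 |
| south run | 19 | 0.0278 |
| south run | 36 | 0.0405 |
| south run | 57 | 0.0491 |
| south run | 82 | 0.0499 |
| south run | 110 | 0.0508 |
| east run | 6.3 | 0.0094 |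
| east run | 19 | 0.0252 |
| east run | 36 | 0.0343 |
| east run | 57 | 0.0410 |
| east run | 82 | 0.0419 |
| east run | 110 | 0.0437 |
| south-east run | 6.3 | 0.0152 |
| south-east run | 19 | 0.0350 |
| south-east run | 36 | 0.0486 |
| south-east run | 57 | 0.0543 |
| south-east run | 82 | 0.0574 |
| south-east run | 110 | 0.0585 |
| north run | 6.3 | 0.0985 |
| north run | 19 | 0.1408 |
| north run | 36 | 0.1427 |
| north run | 57 | 0.1412 |
| north run | 82 | 0.1408 |
| north run | 110 | 0.1409 |

(each reading ± 8 × 10⁻⁴ M)

- the power of [J] that the first rate follows, about the charge of the south run; measure it at two percent of X made into E
- the power of [X] that the first rate follows, about the charge of the south run; measure it at two percent of X made into E (one fixed amount of E, the same in the runs compared)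
- E in the north-west run at 110 min, as a share of the X charged

- Overall: X + J -> E, with L as catalyst.
- Constant volume, constant temperature.
- Readings of a species count what is bound in complexes too.
- "The second partner" is J.
- An order is taken over about fifteen percent of the charge, up and down.

- Take r, the first rate, as the first reading of E divided by its time, which gives 0.00187 M min⁻¹ in the south run, 0.00149 M min⁻¹ in the east run and 0.00241 M min⁻¹ in the south-east run.
- South against south-east changes J alone, so r follows [J] to a power of about 0.634, and east then puts the power of [X] near −0.208; these are rough readings, because each first reading carries a scatter of 8 × 10⁻⁴ M.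
- The south run slows: between 36 min and 57 min its rate is 4.10 × 10⁻⁴ M min⁻¹, lower than r by a factor of 4.57, while the J turned into E, reckoned from the readings, gives a factor of 1.13, so the readings show a slowing that this use of J does not cover.
- So fold the accumulated slowing into one quantity, the reach τ, the time the first rate would need to make the final E of a run, which I reckon for the south run as 27.1 min.
- The north-west run has the J and L of the south run, so I lend it that reach. Its lower X gives a first rate of 0.00227 M min⁻¹, and r times τ gives 0.0615 M, which is 61.5% of the X charged.
- Now put that answer back, with X as the limiting reagent of the north-west charge: counting X turned into E and no other use of it, midway to its final E the south run has 89.8% of its charge not turned into E, while the north-west run would have 69.3%. Scaling by that ratio gives 0.0474 M, and going round until the answer stops moving gives 0.0510 M, or 51.0%.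
- The forecast, reasoning from turnovers per L, “so the catalyst dies with turnover”, gives 0.67 for J, −0.3 for X and 50% for the north-west share; my X power differs from its value, and my share comes by the rate route.
- The flask gives 0.70 for J, −0.44 for X and 52.3% for the share, so the X power lies lower than the forecast's, while its J power and share stand within their margins.

    L + X ⇌ LX, settled at all times (40.90 L mol⁻¹)
    L + J ⇌ LJ, settled at all times (0.9070 L mol⁻¹)
    LX + LJ → E + 2 L (56820 L mol⁻¹ min⁻¹)
    2 J → Qa (0.3198 L mol⁻¹ min⁻¹)
    2 X → Zu (0.4980 L mol⁻¹ min⁻¹)

- On my first rate, the north-west result is a reach of 23.1 min, and in the simulated run without the path from two J to Qa the share rises from 52.3% to 64.1%, a reach of 28.3 min, so the reach is partly the time that J survives that path. It is not carried unchanged to the north run, with L at 0.00390 M: there the rate at the simulated point stands 9.1 times the south rate, and final E over that rate gives 8.30 min, shorter than the south run's 27.2 min.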